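**Retrosynthetic overview**
1. Stilbene C=C: Mizoroki–Heck coupling of a ring A styrene with 5-iodoresorcinol (last step); the styrene comes from the ring A aldehyde by Wittig methylenation.
2. Dioxane ring (the only ring made; all three benzene rings are bought): closed by acid through a p-quinone methide (O1–C2 bond), trans by thermodynamic control.
3. Key C2–C3 bond: the oxygen-bearing carbon of a ring A allyl ether is used as the nucleophile (a (Z)-γ-aryloxyallyl-diisopinocampheylborane, an α-aryloxy carbanion equivalent) towards MOM-protected syringaldehyde. This sets both stereocentres; the vinyl group is then cut to CH2OH.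
4. Ring A: 3,4,5-trihydroxybenzaldehyde, 4-O-allylated selectively, so the O4–C3 ether bond is in place from step 1.
5. Order of events: O4–C3 ether (step 1) → C2–C3 bond (step 5) → dioxane ring (step 7) → stilbene (steps 8–9).

Assumption: the target is the (2S,3S)-trans isomer encoded by the SMILES, and "(+)-Ipc2BOMe" means the B-methoxydiisopinocampheylborane made from (−)-α-pinene.

**Route**

Step 1
Reactants: 1 3,4,5-trihydroxybenzaldehyde; 2 allyl bromide
Product: 3 4-(allyloxy)-3,5-dihydroxybenzaldehyde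
Conditions: KHCO3 (1.05 equiv), DMF, rt, 16 h
Reagents that add atoms: none
Why: the 4-OH (para to CHO, flanked by two hydrogen-bonding OH groups) is the most acidic, so one equivalent of weak base gives only that phenoxide, which undergoes Williamson etherification (SN2) with allyl bromide.

Step 2
Reactants: 3 4-(allyloxy)-3,5-dihydroxybenzaldehyde
Product: 4 2-[4-(allyloxy)-3,5-dihydroxyphenyl]-1,3-dioxolane
Conditions: HOCH2CH2OH (5 equiv), TsOH·H2O (2 mol%), toluene, reflux (Dean–Stark)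
Reagents that add atoms: ethylene glycol, OCCO
Why: acid-catalysed acetalisation with azeotropic water removal masks the aldehyde against s-BuLi, the allylborane and NaBH4, and is done before MOM protection because acid plus diol would strip MOM ethers.

Step 3
Reactants: 4 2-[4-(allyloxy)-3,5-dihydroxyphenyl]-1,3-dioxolane
Product: 5 2-[4-(allyloxy)-3,5-bis(methoxymethoxy)phenyl]-1,3-dioxolane
Conditions: MOMCl (2.6 equiv), i-Pr2NEt (3.5 equiv), CH2Cl2, 0 °C → rt
Reagents that add atoms: chloromethyl methyl ether, COCCl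
Why: amine-buffered O-alkylation (acetal formation) caps both phenols with groups that survive s-BuLi, BF3·OEt2 at −78 °C, ozone and NaBH4 but fall in aqueous acid.

Step 4
Reactants: 6 syringaldehyde (4-hydroxy-3,5-dimethoxybenzaldehyde)
Product: 7 3,5-dimethoxy-4-(methoxymethoxy)benzaldehyde
Conditions: MOMCl (1.5 equiv), i-Pr2NEt (2 equiv), CH2Cl2, 0 °C → reflux
Reagents that add atoms: chloromethyl methyl ether, COCCl
Why: O-alkylation of the hindered phenol removes the acidic proton that would quench the allylborane and protects the 2,6-dimethoxyphenol from ozone.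

Step 5
Reactants: 5 2-[4-(allyloxy)-3,5-bis(methoxymethoxy)phenyl]-1,3-dioxolane; 7 3,5-dimethoxy-4-(methoxymethoxy)benzaldehyde
Product: 12 (1S,2S)-1-[3,5-dimethoxy-4-(methoxymethoxy)phenyl]-2-[4-(1,3-dioxolan-2-yl)-2,6-bis(methoxymethoxy)phenoxy]but-3-en-1-ol, via allyllithium 8 (not isolated), via borate 9 (not isolated), via allylborane 10 (not isolated), via borinate 11 (not isolated)
Conditions: 5 (1.3 equiv), s-BuLi (1.25 equiv), THF, −78 °C, 30 min; (+)-Ipc2BOMe (1.3 equiv), −78 °C, 1 h; BF3·OEt2 (1.3 equiv) then 7 (1.0 equiv), −78 °C, 4 h; 3 M NaOH, 30% H2O2, 0 °C → rt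
Reagents that add atoms: none
Why: Brown asymmetric γ-alkoxyallylboration, in which kinetic α-deprotonation gives the chelated (Z)-oxyallyllithium, boron enters at the carbon remote from oxygen, and the (Z)-allylborane delivers its oxygen-bearing carbon to the aldehyde through a closed chair transition state (Z → syn) while the isopinocampheyl groups from (−)-α-pinene select the Re face of 7, so both stereocentres form as (1S,2S) in the C–C bond-forming event.

Step 6
Reactants: 12 (1S,2S)-1-[3,5-dimethoxy-4-(methoxymethoxy)phenyl]-2-[4-(1,3-dioxolan-2-yl)-2,6-bis(methoxymethoxy)phenoxy]but-3-en-1-ol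
Product: 14 (1S,2S)-1-[3,5-dimethoxy-4-(methoxymethoxy)phenyl]-2-[4-(1,3-dioxolan-2-yl)-2,6-bis(methoxymethoxy)phenoxy]propane-1,3-diol, via aldehyde 13 (not isolated)
Conditions: O3, CH2Cl2/MeOH 3:1, −78 °C (Sudan Red 7B end point); NaBH4 (6 equiv), −78 → 0 °C
Reagents that add atoms: ozone, [O-][O+]=O
Why: ozonolysis of the only alkene with reductive work-up turns the vinyl group into CH2OH, and reducing the α-aryloxy aldehyde at −78 °C before it can enolise leaves both stereocentres untouched.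

Step 7
Reactants: 14 (1S,2S)-1-[3,5-dimethoxy-4-(methoxymethoxy)phenyl]-2-[4-(1,3-dioxolan-2-yl)-2,6-bis(methoxymethoxy)phenoxy]propane-1,3-diol
Product: 17 (2S,3S)-5-hydroxy-2-(4-hydroxy-3,5-dimethoxyphenyl)-3-(hydroxymethyl)-2,3-dihydro-1,4-benzodioxine-7-carbaldehyde (aryl-bearing carbon numbered C2), via triphenol aldehyde 15 (not isolated), via quinone methide 16 (not isolated)
Conditions: 3 M aq HCl/THF 1:1 (0.02 M), 45 °C, 4 h, N2
Reagents that add atoms: water, O
Why: acid hydrolysis removes the three MOM ethers and the dioxolane, then acid-catalysed ionisation of the p-hydroxybenzylic alcohol gives a quinone methide that is trapped reversibly by either of the two equivalent ring A phenols (6-membered ring), so C3 keeps its (S) configuration from step 5 and C2 settles as (S) in the thermodynamically preferred trans-diequatorial benzodioxane.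

Step 8
Reactants: 17 (2S,3S)-5-hydroxy-2-(4-hydroxy-3,5-dimethoxyphenyl)-3-(hydroxymethyl)-2,3-dihydro-1,4-benzodioxine-7-carbaldehyde
Product: 18 2,6-dimethoxy-4-[(2S,3S)-5-hydroxy-3-(hydroxymethyl)-7-vinyl-2,3-dihydro-1,4-benzodioxin-2-yl]phenol
Conditions: Ph3PCH3Br (5 equiv), KOtBu (5 equiv), THF, 0 °C; then 17, 0 °C → rt, 1 h; NH4Cl (aq)
Reagents that add atoms: methyltriphenylphosphonium bromide, C[P+](c1ccccc1)(c1ccccc1)c1ccccc1.[Br-]
Why: Wittig methylenation with excess ylide (three equivalents are spent on the OH groups), in which the ring A phenoxide is meta to the aldehyde and does not deactivate it, and no stereocentre is involved.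

Step 9
Reactants: 18 2,6-dimethoxy-4-[(2S,3S)-5-hydroxy-3-(hydroxymethyl)-7-vinyl-2,3-dihydro-1,4-benzodioxin-2-yl]phenol; 19 5-iodoresorcinol (5-iodobenzene-1,3-diol)
Product: 20 5-{(E)-2-[(2S,3S)-5-hydroxy-2-(4-hydroxy-3,5-dimethoxyphenyl)-3-(hydroxymethyl)-2,3-dihydro-1,4-benzodioxin-7-yl]vinyl}benzene-1,3-diol (CNP0319597.1)
Conditions: 19 (1.2 equiv), Pd(OAc)2 (5 mol%), P(o-tol)3 (10 mol%), Et3N (3 equiv), degassed DMF, 90 °C, 12 h
Reagents that add atoms: none
Why: Mizoroki–Heck reaction in which oxidative addition of the aryl iodide to zerovalent palladium, syn-insertion at the unsubstituted styrene carbon and syn-β-hydride elimination give the (E)-stilbene, free phenols being tolerated and the two stereocentres untouched.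

**Compound list**
1 | 3,4,5-trihydroxybenzaldehyde | O=Cc1cc(O)c(O)c(O)c1 | starting material
2 | allyl bromide | C=CCBr | starting material
3 | 4-(allyloxy)-3,5-dihydroxybenzaldehyde | O=Cc1cc(O)c(OCC=C)c(O)c1 | intermediate
4 | 2-[4-(allyloxy)-3,5-dihydroxyphenyl]-1,3-dioxolane | C=CCOc1c(O)cc(cc1O)C1OCCO1 | intermediate
5 | 2-[4-(allyloxy)-3,5-bis(methoxymethoxy)phenyl]-1,3-dioxolane | C=CCOc1c(OCOC)cc(cc1OCOC)C1OCCO1 | intermediate
6 | syringaldehyde | COc1cc(C=O)cc(OC)c1O | starting material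
7 | 3,5-dimethoxy-4-(methoxymethoxy)benzaldehyde | COCOc1c(OC)cc(C=O)cc1OC | intermediate
8 | (Z)-3-[4-(1,3-dioxolan-2-yl)-2,6-bis(methoxymethoxy)phenoxy]allyllithium | [Li]C/C=C\Oc1c(OCOC)cc(cc1OCOC)C1OCCO1 | intermediate
9 | lithium {(Z)-3-[4-(1,3-dioxolan-2-yl)-2,6-bis(methoxymethoxy)phenoxy]allyl}(methoxy)diisopinocampheylborate | [Li+].CO[B-](C/C=C\Oc1c(OCOC)cc(cc1OCOC)C1OCCO1)([C@H]1C[C@H]2C[C@@H]([C@@H]1C)C2(C)C)[C@H]1C[C@H]2C[C@@H]([C@@H]1C)C2(C)C | intermediate
10 | {(Z)-3-[4-(1,3-dioxolan-2-yl)-2,6-bis(methoxymethoxy)phenoxy]allyl}diisopinocampheylborane (Ipc from (−)-α-pinene) | B(C/C=C\Oc1c(OCOC)cc(cc1OCOC)C1OCCO1)([C@H]1C[C@H]2C[C@@H]([C@@H]1C)C2(C)C)[C@H]1C[C@H]2C[C@@H]([C@@H]1C)C2(C)C | intermediate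
11 | O-diisopinocampheylborinate of 12 | COCOc1c(OC)cc(cc1OC)[C@H](OB([C@H]2C[C@H]3C[C@@H]([C@@H]2C)C3(C)C)[C@H]2C[C@H]3C[C@@H]([C@@H]2C)C3(C)C)[C@@H](Oc1c(OCOC)cc(cc1OCOC)C1OCCO1)C=C | intermediate
12 | (1S,2S)-1-[3,5-dimethoxy-4-(methoxymethoxy)phenyl]-2-[4-(1,3-dioxolan-2-yl)-2,6-bis(methoxymethoxy)phenoxy]but-3-en-1-ol | COCOc1c(OC)cc(cc1OC)[C@H](O)[C@@H](Oc1c(OCOC)cc(cc1OCOC)C1OCCO1)C=C | intermediate
13 | (2R,3S)-3-[3,5-dimethoxy-4-(methoxymethoxy)phenyl]-2-[4-(1,3-dioxolan-2-yl)-2,6-bis(methoxymethoxy)phenoxy]-3-hydroxypropanal | COCOc1c(OC)cc(cc1OC)[C@H](O)[C@@H](Oc1c(OCOC)cc(cc1OCOC)C1OCCO1)C=O | intermediate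
14 | (1S,2S)-1-[3,5-dimethoxy-4-(methoxymethoxy)phenyl]-2-[4-(1,3-dioxolan-2-yl)-2,6-bis(methoxymethoxy)phenoxy]propane-1,3-diol | COCOc1c(OC)cc(cc1OC)[C@H](O)[C@@H](Oc1c(OCOC)cc(cc1OCOC)C1OCCO1)CO | intermediate
15 | 4-{[(1S,2S)-1,3-dihydroxy-1-(4-hydroxy-3,5-dimethoxyphenyl)propan-2-yl]oxy}-3,5-dihydroxybenzaldehyde | COc1cc(cc(OC)c1O)[C@H](O)[C@@H](Oc1c(O)cc(C=O)cc1O)CO | intermediate
16 | 4-{[(2R)-1-hydroxy-3-(3,5-dimethoxy-4-oxocyclohexa-2,5-dien-1-ylidene)propan-2-yl]oxy}-3,5-dihydroxybenzaldehyde (p-quinone methide) | COC1=CC(=C[C@@H](Oc2c(O)cc(C=O)cc2O)CO)C=C(OC)C1=O | intermediate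
17 | (2S,3S)-5-hydroxy-2-(4-hydroxy-3,5-dimethoxyphenyl)-3-(hydroxymethyl)-2,3-dihydro-1,4-benzodioxine-7-carbaldehyde | COc1cc([C@@H]2Oc3cc(C=O)cc(O)c3O[C@H]2CO)cc(OC)c1O | intermediate
18 | 2,6-dimethoxy-4-[(2S,3S)-5-hydroxy-3-(hydroxymethyl)-7-vinyl-2,3-dihydro-1,4-benzodioxin-2-yl]phenol | COc1cc([C@@H]2Oc3cc(C=C)cc(O)c3O[C@H]2CO)cc(OC)c1O | intermediate
19 | 5-iodoresorcinol | Oc1cc(O)cc(I)c1 | starting material
20 | 5-{(E)-2-[(2S,3S)-5-hydroxy-2-(4-hydroxy-3,5-dimethoxyphenyl)-3-(hydroxymethyl)-2,3-dihydro-1,4-benzodioxin-7-yl]vinyl}benzene-1,3-diol (CNP0319597.1) | COc1cc([C@@H]2Oc3cc(/C=C/c4cc(O)cc(O)c4)cc(O)c3O[C@H]2CO)cc(OC)c1O | target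

**Step count**
Total: 9 steps. Longest linear sequence: 8 steps (1, 2, 3, 5, 6, 7, 8, 9); step 4 is a one-step side branch.

**Steps most likely to fail, with fallbacks**

Step 5 (key coupling). Risks: ring lithiation next to the MOM ethers competing with allylic deprotonation; BF3·OEt2 touching the dioxolane; lower ee than with simple allyl ethers. If ee is short of requirement, 17 is recrystallised. Fallback, setting out from 5 (and 7) and coming back at 14: Lemieux–von Rudloff cleavage of the allyl group of 5 (KMnO4 cat., NaIO4, K2CO3, t-BuOH/H2O) gives 2-[4-(1,3-dioxolan-2-yl)-2,6-bis(methoxymethoxy)phenoxy]acetic acid F1. Its pivaloyl mixed anhydride is treated with lithiated (R)-4-benzyl-1,3-oxazolidin-2-one to give the N-(aryloxyacetyl)oxazolidinone F2. Bu2BOTf/i-Pr2NEt enolisation and addition of 7 (Evans syn-aldol, CH2Cl2, −78 → 0 °C) give the (2R,3S) syn-aldol adduct F3. LiBH4 (THF/MeOH, 0 °C) removes the auxiliary reductively and gives diol 14 directly, so steps 5 and 6 are bypassed and the route resumes at step 7.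

Step 7 (deprotection and ring closure in one pot). Risks: enol-ether formation from the benzylic cation, capture of released formaldehyde by the syringyl ring, incomplete trans selectivity. Fallback, setting out from 14 and coming back at 17: Me3SiBr (excess, CH2Cl2, −20 → 0 °C) cleaves the three MOM ethers, opens the dioxolane and replaces the benzylic hydroxyl by bromide. Brief aqueous work-up gives the benzylic bromide F4 (both epimers at the C–Br carbon). Shaking with NaHCO3 (aq)/CH2Cl2 expels bromide to give quinone methide 16, which closes under base by intramolecular oxa-1,6-addition to trans-17. Ring closure is then a discrete, acid-free event.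

Step 9 (Heck coupling with five free OH groups). Risks: oxidation or oligomerisation of the polyphenolic styrene and stilbene at 90 °C, 1,1-diaryl regioisomer. Fallback, setting out from 18 (and 19) and coming back at 20: Ac2O/pyridine converts 18 into the triacetate F5 and 19 into 5-iodo-1,3-phenylene diacetate F6. Heck coupling of the two (Pd(OAc)2, PPh3, Et3N, MeCN, 85 °C) gives the (E)-stilbene pentaacetate F7. K2CO3 in degassed MeOH at 0 °C removes the five acetates to give 20.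

**Further compounds**
F1 | step 5 | 2-[4-(1,3-dioxolan-2-yl)-2,6-bis(methoxymethoxy)phenoxy]acetic acid | OC(=O)COc1c(OCOC)cc(cc1OCOC)C1OCCO1
F2 | step 5 | (R)-4-benzyl-3-{2-[4-(1,3-dioxolan-2-yl)-2,6-bis(methoxymethoxy)phenoxy]acetyl}-1,3-oxazolidin-2-one | O=C(COc1c(OCOC)cc(cc1OCOC)C1OCCO1)N1[C@H](Cc2ccccc2)COC1=O
F3 | step 5 | (R)-4-benzyl-3-{(2R,3S)-3-[3,5-dimethoxy-4-(methoxymethoxy)phenyl]-2-[4-(1,3-dioxolan-2-yl)-2,6-bis(methoxymethoxy)phenoxy]-3-hydroxypropanoyl}-1,3-oxazolidin-2-one | COCOc1c(OC)cc(cc1OC)[C@H](O)[C@@H](Oc1c(OCOC)cc(cc1OCOC)C1OCCO1)C(=O)N1[C@H](Cc2ccccc2)COC1=O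
F4 | step 7 | 4-{[(2S)-1-bromo-3-hydroxy-1-(4-hydroxy-3,5-dimethoxyphenyl)propan-2-yl]oxy}-3,5-dihydroxybenzaldehyde (both epimers at C–Br) | COc1cc(cc(OC)c1O)C(Br)[C@@H](Oc1c(O)cc(C=O)cc1O)CO
F5 | step 9 | triacetate of 18 | COc1cc([C@@H]2Oc3cc(C=C)cc(OC(C)=O)c3O[C@H]2COC(C)=O)cc(OC)c1OC(C)=O
F6 | step 9 | 5-iodo-1,3-phenylene diacetate | CC(=O)Oc1cc(I)cc(OC(C)=O)c1
F7 | step 9 | pentaacetate of 20 | COc1cc([C@@H]2Oc3cc(/C=C/c4cc(OC(C)=O)cc(OC(C)=O)c4)cc(OC(C)=O)c3O[C@H]2COC(C)=O)cc(OC)c1OC(C)=O
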